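The route rests on opening the pyrrole ring of the 6-bromoindole at C3–C3a and N1–C2. C2 and C3 of that ring originate as the sp carbons of a triethylsilyl-capped ethynyl group on imidazole C4, whereas the benzene ring, N1 and the C6 bromine are delivered ready-made by 5-bromo-2-iodoaniline. A single palladium-catalysed heteroannulation thus unites both halves and closes the five-membered ring, the silyl group ending at C2 as a traceless blocking group. The precursor is a doubly SEM-protected 2-(indol-3-yl)imidazole bearing the silylalkyne at C4, obtained as one regioisomer by way of a symmetric 4,5-diiodide.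

Key step: step 6

Remark: SEM = 2-(trimethylsilyl)ethoxymethyl. The two imidazole nitrogens of the target are tautomerically equivalent, so the SEM position does not affect the final structure; it is placed on N1, remote from C4, to keep the alkyne unhindered.

Step 1
Reactants: 1 indole-3-carboxaldehyde, 2 glyoxal
Product: 3 2-(1H-indol-3-yl)-1H-imidazole
Conditions: glyoxal (40% aq, 2 equiv), conc. aq NH3 (excess), MeOH, 0 °C to rt
Reagents that add atoms: ammonia, N
Why: Debus–Radziszewski imidazole synthesis, in which the glyoxal–ammonia diimine condenses with the aldehyde carbon of 1 and aromatises by loss of water, so that this carbon becomes imidazole C2; excess glyoxal and ammonia offset the low electrophilicity of the vinylogous formamide.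

Step 2
Reactants: 3 2-(1H-indol-3-yl)-1H-imidazole
Product: 4 4,5-diiodo-2-(1H-indol-3-yl)-1H-imidazole
Conditions: I2 (2.1 equiv), KI, aq NaOH, dioxane, 0 °C to rt
Reagents that add atoms: iodine, I-I
Why: Electrophilic aromatic iodination in which the imidazolide anion formed in aqueous base is by far the most nucleophilic site, so both free imidazole carbons are iodinated while the indole, blocked at C3 and deactivated by the attached azole, should remain untouched.

Step 3
Reactants: 4 4,5-diiodo-2-(1H-indol-3-yl)-1H-imidazole
Product: 5 4,5-diiodo-1-SEM-2-(1-SEM-indol-3-yl)imidazole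
Conditions: NaH (2.5 equiv), SEMCl (2.4 equiv), DMF, 0 °C to rt
Reagents that add atoms: 2-(trimethylsilyl)ethoxymethyl chloride (SEMCl), C[Si](C)(C)CCOCCl
Why: Double N-alkylation of the imidazolide and indolide anions by the reactive chloromethyl ether; because the 4,5-diiodoimidazole is symmetric, attack through either imidazole nitrogen gives the same single product, so no N-regioisomers can arise.

Step 4
Reactants: 5 4,5-diiodo-1-SEM-2-(1-SEM-indol-3-yl)imidazole
Product: 7 4-iodo-1-SEM-2-(1-SEM-indol-3-yl)imidazole, via imidazol-5-ylmagnesium bromide 6 (not isolated)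
Conditions: EtMgBr (1.1 equiv), THF, 0 °C to rt; then H2O
Reagents that add atoms: none
Why: Regioselective iodine–magnesium exchange followed by protonation: only the C5 iodine exchanges, because the C5 carbanion is stabilised by the adjacent SEM-bearing N1 (inductive effect and chelation by the SEM oxygen) and is not opposed by the N3 lone pair, which leaves the C4 iodide in place.

Step 5
Reactants: 7 4-iodo-1-SEM-2-(1-SEM-indol-3-yl)imidazole, 8 triethylsilylacetylene
Product: 9 1-SEM-2-(1-SEM-indol-3-yl)-4-[(triethylsilyl)ethynyl]imidazole
Conditions: 8 (1.5 equiv), PdCl2(PPh3)2 (5 mol %), CuI (10 mol %), Et3N, DMF, 50 °C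
Reagents that add atoms: none
Why: Sonogashira coupling of a heteroaryl iodide with a terminal alkyne; the triethylsilyl cap on the alkyne is stable to amine base and CuI, and both nitrogens are masked so that no palladium or copper azolide can form.

Step 6
Reactants: 9 1-SEM-2-(1-SEM-indol-3-yl)-4-[(triethylsilyl)ethynyl]imidazole, 10 5-bromo-2-iodoaniline
Product: 11 6-bromo-3-[1-SEM-2-(1-SEM-indol-3-yl)imidazol-4-yl]-2-(triethylsilyl)-1H-indole
Conditions: 10 (1.3 equiv), Pd(OAc)2 (10 mol %), LiCl (1 equiv), Na2CO3 (3 equiv), DMF, 100 °C, argon
Reagents that add atoms: none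
Why: Larock heteroannulation, whose closest precedent is the union of ortho-iodoanilines with aryl(silyl)alkynes to 2-silyl-3-arylindoles. Pd(OAc)2 is reduced in the flask to zerovalent palladium, which undergoes oxidative addition at the weak C–I bond of 10; the resulting arylpalladium iodide coordinates the alkyne of 9 and inserts it in a syn fashion, creating the C3–C3a bond at the imidazole-bearing alkyne carbon and leaving palladium on the carbon that holds SiEt3. Intramolecular attack of the NH2 group on palladium gives a six-membered azapalladacycle, and C–N reductive elimination (N1–C2 bond) closes the five-membered pyrrole ring, so the ring arises by a formal (3+2) annulation that ends in a carbon–nitrogen bond-forming ring contraction from palladium. No stereocentre is created. Two selectivities are required: C–I over C–Br, secured by the lower C–I bond strength under phosphine-free conditions and a small excess of 10, and insertion regiochemistry, secured by the bulk of SiEt3, which prefers the position next to the long C–Pd bond over that next to the short forming C–C bond. LiCl supplies chloride that keeps the zerovalent palladium species active, and the SEM group on imidazole N1 prevents formation of an inert palladium azolide.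

Step 7
Reactants: 11 6-bromo-3-[1-SEM-2-(1-SEM-indol-3-yl)imidazol-4-yl]-2-(triethylsilyl)-1H-indole
Product: 13 nortopsentin C, via C2-desilylated bis-SEM indole 12 (not isolated)
Conditions: Bu4NF (TBAF, 1 M in THF, 10 equiv), ethylenediamine (6 equiv), THF, rt then 70 °C
Reagents that add atoms: none
Why: Fluoride-mediated global deprotection in which fluoride first cleaves the indole C2–Si bond (protodesilylation to 12) and, on heating, attacks the trimethylsilyl groups of both SEM ethers, releasing ethylene and N-hydroxymethyl anions that collapse to the free N–H groups while ethylenediamine scavenges the formaldehyde; the aryl bromide is inert to fluoride.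

Compound list
1 | indole-3-carboxaldehyde | O=Cc1c[nH]c2ccccc12 | starting material
2 | glyoxal (40% aqueous solution) | O=CC=O | starting material
3 | 2-(1H-indol-3-yl)-1H-imidazole | c1c[nH]c(n1)-c1c[nH]c2ccccc12 | intermediate
4 | 4,5-diiodo-2-(1H-indol-3-yl)-1H-imidazole | Ic1nc([nH]c1I)-c1c[nH]c2ccccc12 | intermediate
5 | 4,5-diiodo-1-SEM-2-(1-SEM-indol-3-yl)imidazole (SEM on imidazole N1 and on indole N1) | Ic1nc(-c2cn(COCC[Si](C)(C)C)c3ccccc23)n(COCC[Si](C)(C)C)c1I | intermediate
6 | [4-iodo-1-SEM-2-(1-SEM-indol-3-yl)imidazol-5-yl]magnesium bromide | Br[Mg]c1c(I)nc(-c2cn(COCC[Si](C)(C)C)c3ccccc23)n1COCC[Si](C)(C)C | intermediate (not isolated)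
7 | 4-iodo-1-SEM-2-(1-SEM-indol-3-yl)imidazole | Ic1cn(COCC[Si](C)(C)C)c(n1)-c1cn(COCC[Si](C)(C)C)c2ccccc12 | intermediate
8 | triethylsilylacetylene | CC[Si](CC)(CC)C#C | starting material
9 | 1-SEM-2-(1-SEM-indol-3-yl)-4-[(triethylsilyl)ethynyl]imidazole | CC[Si](CC)(CC)C#Cc1cn(COCC[Si](C)(C)C)c(n1)-c1cn(COCC[Si](C)(C)C)c2ccccc12 | intermediate
10 | 5-bromo-2-iodoaniline | Nc1cc(Br)ccc1I | starting material
11 | 6-bromo-3-[1-SEM-2-(1-SEM-indol-3-yl)imidazol-4-yl]-2-(triethylsilyl)-1H-indole | CC[Si](CC)(CC)c1[nH]c2cc(Br)ccc2c1-c1cn(COCC[Si](C)(C)C)c(n1)-c1cn(COCC[Si](C)(C)C)c2ccccc12 | intermediate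
12 | 6-bromo-3-[1-SEM-2-(1-SEM-indol-3-yl)imidazol-4-yl]-1H-indole | Brc1ccc2c(c1)[nH]cc2-c1cn(COCC[Si](C)(C)C)c(n1)-c1cn(COCC[Si](C)(C)C)c2ccccc12 | intermediate (not isolated)
13 | nortopsentin C, 6-bromo-3-[2-(1H-indol-3-yl)-1H-imidazol-4-yl]-1H-indole | Brc1ccc2c(-c3c[nH]c(-c4c[nH]c5ccccc45)n3)c[nH]c2c1 | target

Total step count: 7. Longest linear sequence: 7 steps (1 to 13).

Steps most likely to fail

1. Step 6. The annulation may stall if imidazole N3 of the hindered, electron-rich alkyne sequesters palladium. It may also drift into oligomeric coupling through late oxidative addition at C–Br bonds, or lose regiocontrol in the alkyne insertion. Premature loss of the C2 silyl group would be harmless, since that material is 12. The fallback forms the imidazole C4–indole C3 bond by cross-coupling and sets out from iodide 7. Commercial 6-bromoindole is N-silylated (NaH, iPr3SiCl, THF) to 6-bromo-1-(triisopropylsilyl)indole F1. F1 is borylated at C3, the bulky silyl group shielding C2 and C7 ([Ir(OMe)(cod)]2, 4,4'-di-tert-butyl-2,2'-bipyridine, B2pin2, THF, 60 °C), to give 6-bromo-3-(pinacolboryl)-1-(triisopropylsilyl)indole F2. Suzuki–Miyaura coupling of F2 with 7 (PdCl2(dppf), K3PO4, dioxane/H2O, 80 °C), in which the heteroaryl C–I bond should react ahead of the aryl C–Br bond, gives 6-bromo-3-[1-SEM-2-(1-SEM-indol-3-yl)imidazol-4-yl]-1-(triisopropylsilyl)indole F3. Treating F3 under the conditions of step 7 removes the N-silyl group and both SEM groups, and the route is rejoined at 13.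

2. Step 7. Cleavage of the indole N-SEM group by fluoride may stop at the N-hydroxymethyl stage or remain incomplete, giving partly protected mixtures. The fallback replaces fluoride by an acid stage and a base stage and sets out from 11. Trifluoroacetic acid in CH2Cl2 at rt should effect ipso-protodesilylation at indole C2 and cleave both SEM acetals, giving 6-bromo-3-{1-(hydroxymethyl)-2-[1-(hydroxymethyl)indol-3-yl]imidazol-4-yl}-1H-indole F4. Treatment of crude F4 with aqueous NH3 in MeOH (rt to 50 °C) releases formaldehyde from both hemiaminals, and the route is rejoined at 13.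

3. Step 1. Addition to the poorly electrophilic, vinylogous-amide aldehyde may be slow, while glyoxal and ammonia self-condense to oligomers, so conversion to the imidazole could be low. The fallback builds the ring at the dihydro oxidation level and sets out from 1. Condensation with ethylenediamine in tBuOH gives the aminal 2-(1H-indol-3-yl)imidazolidine F5. F5 is oxidised in the same flask (I2, K2CO3, 70 °C) to 2-(1H-indol-3-yl)-4,5-dihydro-1H-imidazole F6. Dehydrogenation of F6 with activated MnO2 in refluxing toluene gives the imidazole, and the route is rejoined at 3.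

Further compounds
F1 | step 6 | 6-bromo-1-(triisopropylsilyl)indole | CC(C)[Si](C(C)C)(C(C)C)n1ccc2ccc(Br)cc21
F2 | step 6 | 6-bromo-3-(4,4,5,5-tetramethyl-1,3,2-dioxaborolan-2-yl)-1-(triisopropylsilyl)indole | CC(C)[Si](C(C)C)(C(C)C)n1cc(B2OC(C)(C)C(C)(C)O2)c2ccc(Br)cc21
F3 | step 6 | 6-bromo-3-[1-SEM-2-(1-SEM-indol-3-yl)imidazol-4-yl]-1-(triisopropylsilyl)indole | CC(C)[Si](C(C)C)(C(C)C)n1cc(-c2cn(COCC[Si](C)(C)C)c(n2)-c2cn(COCC[Si](C)(C)C)c3ccccc23)c2ccc(Br)cc21
F4 | step 7 | 6-bromo-3-{1-(hydroxymethyl)-2-[1-(hydroxymethyl)indol-3-yl]imidazol-4-yl}-1H-indole | OCn1cc(-c2c[nH]c3cc(Br)ccc23)nc1-c1cn(CO)c2ccccc12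
F5 | step 1 | 2-(1H-indol-3-yl)imidazolidine | C1CNC(N1)c1c[nH]c2ccccc12
F6 | step 1 | 2-(1H-indol-3-yl)-4,5-dihydro-1H-imidazole | C1CN=C(N1)c1c[nH]c2ccccc12
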